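Turn each step into a time at the charged amounts and lay those times against the 3.0 min asked of maple and ash.

the same everywhere: substrate 0.33 M
- midnight: reagent 0.22 M; run made earlier
- spring: reagent 0.65 M; run made earlier
- maple: reagent 0.860 M; time 3.0 min
- ash: reagent 0.430 M; time 3.0 min

| run | time / s | over-reaction product / % | target / % | substrate / % | intermediate / % |
|---|---|---|---|---|---|
| midnight | 15.0 | 0 | 2 | 92 | 5 |
| midnight | 40.0 | 0 | 4 | 83 | 18 |
| midnight | 80.0 | 3 | 5 | 70 | 21 |
| midnight | 120 | 2 | 8 | 66 | 26 |
| spring | 15.0 | 0 | 1 | 78 | 18 |
| spring | 40.0 | 0 | 4 | 55 | 37 |
| spring | 80.0 | 10 | 10 | 36 | 47 |
| spring | 120 | 14 | 7 | 27 | 49 |

(each reading ± 1.5 percentage points)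

- which of these there is most of at the end, counted by the substrate in it, maple (target / intermediate / over-reaction product / substrate)
- which of these there is most of at the end, counted by the substrate in it, ash (target / intermediate / over-reaction product / substrate)
- amount of the one of these that there is most of at the end, in percent of the substrate charged, maple
- amount of the one of these that there is most of at the end, in percent of the substrate charged, ash

- the numbers in the tables scatter with a standard deviation of 1.5 percentage points
- steps that have been proposed: substrate + reagent -> intermediate + released group; intermediate <-> target; reagent + target -> over-reaction product

I start with the slowest rung. Trapezoids give the time-integral of c(intermediate) up to the last reading, and I divide it by the target plus over-reaction product then present. The spring run gives 3.51 min, and the midnight run gives 3.41 min. This ratio is the exit time of the intermediate, its mean stay in that pool as read from the readings, and I use the spring value for both flasks.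

The faster rung is uptake, pseudo-first-order in substrate. The spring substrate reading at 40.0 s gives k1 = 0.0260 M⁻¹ s⁻¹. With c(reagent) taken as its charge less half of c(substrate), the uptake time is 0.924 min in maple and 2.42 min in ash. Both are shorter than the exit time, and the asked time is shorter than the exit time too.

Two consecutive first-order pools then give me, for maple, intermediate 52.5% and substrate 3.89%. Taking target at the spring reading of 10%, over-reaction product comes to 33.6%. For ash I get intermediate 43.8% and substrate 29.0%.

The forecast names intermediate at 47% (40% to 54%) for maple and intermediate at 44% (39% to 50%) for ash, and says of maple: “Intermediate has passed its maximum but probably still leads, though over-reaction product is closing in.” My leaders are the same, and my maple figure stands higher.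

    substrate + reagent → intermediate + released group (k = 0.0251 M⁻¹ s⁻¹)
    intermediate ⇌ target (K = 0.430, k = 0.00855 s⁻¹)
    reagent + target → over-reaction product (k = 0.0578 M⁻¹ s⁻¹)

Maple ends with intermediate at 45.9%, and ash with intermediate at 41.8%. At the end of maple, intermediate is made at 0.370 of the rate at which it is used up. Over the second half of maple, the exit time 3.51 min sends out 22 percentage points, and the flask shows 23 points. Over the second half of ash, it sends out 17 points, and the flask shows 14 points.

(The numbers in the tables were generated by integration on assumed constants, and the scatter is random.)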